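## The problem

Target 25 is a trans-fused bicyclic sesquiterpene ether (drimane numbering throughout). Ring A is a cyclohexanone with the C3 ketone next to the C4 gem-dimethyl group, ring B is a cyclohexene (C7=C8, methyl on C8), and C9 carries the CH2–O–(7-coumarinyl) arm (C11). Three contiguous stereocentres, (5S,9S,10R), must be set: H5 is trans to the angular C10 methyl, and C11 lies on the face opposite that methyl, the axial position that protonation of a C9 enolate from the open face would not give. C10 is quaternary and cannot be corrected later, so it must come from a stereospecific event. A stereocentre at C5 can control C10 through ring A, but C9 can be tied to C10 only through an ordered cyclic transition state, because the C9–C10 bond is exocyclic until ring B exists. The C7=C8 alkene is allylic at C9 and can slip to the tetrasubstituted C8=C9 or an exocyclic position under acid, base or enolisation, and the same C9–H makes C11 sulfonates prone to elimination. The coumarin (aryl lactone and Michael acceptor) and the C3 ketone will not survive organolithiums, hydrides or strong base, so the coumarin arrives late and the ketone travels masked; the neopentyl C3 oxygen must be present from the start, since no late oxidation would find it. C7 and C8 are the only ring B carbons that are not stereocentres and they hold the only C=C of the carbocycle, so cutting there leaves ring A with all three stereocentres and two alkene arms on neighbouring atoms (allyl on C5, isopropenyl on C9), which is what makes ring-closing metathesis possible.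

## Retrosynthesis

**C3 carbonyl (25 ⇒ 24 ⇒ 23).** No skeletal bond is cut. The ketone is traced to secondary alcohol 24 and its silyl ether 23. A free C3 ketone would not survive the enolate, organolithium and hydride steps, so the oxygen is carried as a TBS ether. The forward steps need only a desilylation and an oxidation that tolerate the coumarin and the alkene.

**Aryl ether (23 ⇒ 21 + 22).** The C11–O bond is cut to give primary alcohol 21 and umbelliferone 22. Displacing a C11 sulfonate would risk elimination towards C9, whereas a Mitsunobu reaction is neutral and suits a phenol of pKa about 8. The cut removes the whole base- and nucleophile-sensitive aromatic lactone from every earlier intermediate. The forward reaction must activate a β-branched primary alcohol.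

**Protecting group and C1=C2 (21 ⇒ 20 ⇒ 19).** No skeletal bond is cut. The PMB ether on C11 is put back (20) and the C1=C2 alkene is re-introduced (19). That alkene is the footprint of the sigmatropic step that makes C10. The forward reduction must tell a cis-disubstituted alkene from the trisubstituted C7=C8 alkene.

**Ring B (19 ⇒ 18).** The C7=C8 double bond is cut to give triene 18 with an allyl group on C5 and an isopropenyl group on C9. Against an elimination or isomerisation approach, this cut makes the alkene between the only two carbons the arms supply. Against annulations that build ring B around C9 or C10, it touches no stereocentre. Precursor 18 is monocyclic. The forward reaction must close a six-membered ring onto a 1,1-disubstituted alkene without engaging C1=C2.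

**Isopropenyl arm (18 ⇒ 17 ⇒ 15).** The C8=CH2 and C8–CH3 bonds are cut in turn, leading through methyl ketone 17 to carboxylic acid 15. This costs two steps, but it lets the carboxyl carbon of a Claisen product become C8, which is what the C9 configuration demands (next paragraph).

**C9–C10 bond (15 ⇒ 12 ⇒ 10 + 11).** The bond is cut by an Ireland–Claisen transform to give ester 12, made from allylic alcohol 10 and acid 11.
- *C10:* the [3,3] shift is suprafacial, so a C2 oxygen trans to the C5 allyl group delivers C9 to the correct face of C10 and leaves only the C1=C2 alkene.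
- *Transition state:* cyclohexenyl ketene acetals prefer a boat-like transition state. Here the chair is further penalised because it pushes the silyloxy-bearing carbon over ring A against the axial C4 methyl.
- *C9:* in the boat from a (Z)-ketene acetal such as 13, the acyl carbon lies over C1 and the outward α-substituent over the C10 methyl. Once ring B is closed through the acyl-derived carbon, that α-substituent is anti to the angular methyl.
- *Consequence:* the arrangement with the carboxyl carbon as C11 and the isopropenyl group on the α-carbon would put C11 syn to the methyl, the wrong C9 epimer. The roles are therefore exchanged: the α-substituent of 11 is the future C11 (as CH2OPMB) and the carboxyl carbon becomes C8.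
- *Cost:* C11 is already at the alcohol oxidation level, so no ester reduction is needed later and the step count stays about even.

**Carbinol and C3 oxygen (10 ⇒ 9 ⇒ 8 ⇒ 7 ⇒ 6).** No skeletal bond is cut. Alcohol 10 is one enantiomer of racemate 9, taken by kinetic resolution because no earlier intermediate offers a reliable catalytic asymmetric entry. Alcohol 9 comes from ketone 8 by hydride delivery anti to the silyloxy group and the axial C4 methyl. The C3 oxygen of 8 comes from enone 6 through silyloxy diene 7 by Rubottom oxidation, which uses the only position (α' to the carbonyl) that addresses this neopentyl carbon.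

**Ring A (6 ⇒ 4 ⇒ 2 + 3, 2 ⇒ 1).** The C10–CH3 and C5–C6 bonds are cut by a Stork–Danheiser sequence. Enone 6 arises from allylated vinylogous ester 4, which comes from ethyl enol ether 2 and allyl bromide 3; 2 comes from dimedone 1. The gem-dimethyl group and both flanking methylenes of dimedone map onto C4, C5 and C3, so all ring A carbons are bought in one piece.

## Roads not taken

**Alternative 1:** The angular methyl is traced back to a cyclopropane (the C10–CH3 bond read as a C9,C10-methano bridge). Hydroxyl-directed cyclopropanation (Et2Zn, CH2I2) of the C9=C10 alkene of allylic alcohol A2 would give methano alcohol A1 on the hydroxyl face. Oxidation to the C8 ketone and dissolving-metal cleavage of the exocyclic C9–CH2 bond would then reveal the C10 methyl and a regiodefined C8/C9 enolate.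
- *Merits:* directed cyclopropanation is dependable. The released enolate can be trapped with a C11 electrophile from the face away from the new methyl, which is exactly the required C9 configuration. The C3 ketone travels as a ketal with no temporary stereocentre. A kinetic enol triflate towards C7 with methyl coupling could place C7=C8.
- *Weak points:* the cyclopropanation face, and so the H5/methyl trans relation, depends on the C8 carbinol, which must be set from C5 across the trigonal C10 with little bias. The octalin requires annulation at the hindered α-carbon next to the gem-dimethyl group. C5 stays epimerisable through a dienolate until the cyclopropane is in place. About seven operations follow A1.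
- *Comparison:* in C9 control and in avoiding the C3 detour this road is as good or better. The chosen plan sets against it a C10 configuration transferred stereospecifically from a carbinol set 1,2 to a silyloxy group, and an alkene fixed by the ring closure itself and not by the regiochemistry of an enolisation.

**Alternative 2:** Ring B is cut at C9–C10 and C7–C8. A Cu(OTf)2/tert-butyl bis(oxazoline)-catalysed endo Diels–Alder reaction of ring A dienyl ether A5 with N-crotonoyl oxazolidinone A4 would give adduct A3, with the C9 acyl group anti to the C10 methyl.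
- *Merits:* two ring B bonds, the quaternary C10 and C9 arise in one convergent step, with absolute configuration from a catalyst. This is clearly better than the chosen plan, which discards half of racemate 9 and needs eleven steps before its key step.
- *Weak points:* the C10 terminus of A5 is fully substituted and carries a Z-substituent, so the s-cis conformer is strained and cycloaddition with a β-substituted dienophile should be slow. The adduct has oxygen at C6 and the alkene at C5=C6, so C6 must be deoxygenated, H5 set, and C7=C8 created by sacrificing the C8 stereocentre in an elimination whose regiochemistry is the very problem.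
- *Comparison:* the chosen plan offers an intramolecular [3,3] shift for the quaternary carbon in place of an intermolecular addition to a hindered diene, and a key-step product with no surplus oxidation in ring B.

**Alternative 3:** Ring A is cut at C1–C10 and C4–C5. A Diels–Alder reaction of silyloxy diene A8 with one of the two equivalent alkenes of 2,6-dimethylbenzoquinone A7 would give cis-fused adduct A6.
- *Merits:* one step from two achiral pieces delivers both rings, all four methyl groups, the C3 oxygen at the right oxidation level (as a silyl enol ether) and the C7=C8 alkene with its methyl. Electronic regiocontrol is matched (the nucleophilic gem-dimethyl terminus goes to the unsubstituted quinone carbon), and enantioselective quinone Diels–Alder catalysis has precedent. In speed of skeleton assembly this road is better.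
- *Weak points:* the diene terminus is gem-dimethylated, so s-cis is disfavoured and two quaternary carbons form. C5 must be inverted to the trans fusion. The C6 carbonyl must be removed and the C9 carbonyl homologated to CH–CH2OAr with C11 anti to the methyl, all next to an ene-dione alkene that reductions and Wolff–Kishner-type deoxygenations tend to move.
- *Comparison:* the chosen plan is longer up to ring B, but its key-step product 19 needs only protecting-group and oxidation-level adjustments at C3 and C11, with the alkene and all three stereocentres final.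

Key step: step 12

**Assumptions and remarks**
- Acid 11, 3-[(4-methoxybenzyl)oxy]propanoic acid, is taken as a purchased building block.
- Compounds 4 and 6–9 are racemic; 8 and 9 are drawn as the enantiomer carried on.
- The C3 silyloxy stereocentre is temporary and is erased in step 17; it is drawn as the epimer expected from steps 5 and 6.

## Route

Step 1
Reactants: 1 dimedone
Product: 2 3-ethoxy-5,5-dimethylcyclohex-2-en-1-one
Conditions: EtOH, p-TsOH (cat.), toluene, reflux, Dean–Stark
Reagents that add atoms: ethanol, CCO
Why: Acid-catalysed enol etherification of a cyclic 1,3-diketone with azeotropic removal of water; dimedone is symmetric, so there is no regiochemical question.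

Step 2
Reactants: 2 3-ethoxy-5,5-dimethylcyclohex-2-en-1-one; 3 allyl bromide
Product: 4 rac-6-allyl-3-ethoxy-5,5-dimethylcyclohex-2-en-1-one
Conditions: LiN(i-Pr)2, THF, −78 °C; then allyl bromide, DMPU, −78 °C → rt
Reagents that add atoms: none
Why: Stork–Danheiser kinetic α'-alkylation of a vinylogous ester: the amide base removes the C6 proton and the lithium enolate is C-allylated by the reactive allylic bromide, forming the future C5–C6 bond as a racemate.

Step 3
Reactants: 4 rac-6-allyl-3-ethoxy-5,5-dimethylcyclohex-2-en-1-one
Product: 6 rac-4-allyl-3,5,5-trimethylcyclohex-2-en-1-one, via tertiary alcohol 5 (not isolated)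
Conditions: MeLi, Et2O, −78 → 0 °C; then 1 M HCl, rt
Reagents that add atoms: methyllithium, [Li]C; water, O
Why: Stork–Danheiser carbonyl transposition: 1,2-addition of MeLi to the vinylogous ester, then acid hydrolysis of the enol ether with loss of water and ethanol should give the β-methyl enone; the new methyl is the future C10 methyl.

Step 4
Reactants: 6 rac-4-allyl-3,5,5-trimethylcyclohex-2-en-1-one
Product: 7 rac-tert-butyldimethyl{[3,3,5-trimethyl-4-(prop-2-en-1-yl)cyclohexa-1,5-dien-1-yl]oxy}silane
Conditions: LiN(i-Pr)2, THF, −78 °C; TBSCl, DMPU, −78 → 0 °C; used crude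
Reagents that add atoms: tert-butyldimethylsilyl chloride, CC(C)(C)[Si](C)(C)Cl
Why: Kinetic α'-deprotonation of the enone at the CH2 between the carbonyl and the gem-dimethyl carbon gives the cross-conjugated enolate, which is trapped on oxygen as the 2-silyloxy diene; low temperature avoids the extended γ-dienolate.

Step 5
Reactants: 7 rac-tert-butyldimethyl{[3,3,5-trimethyl-4-(prop-2-en-1-yl)cyclohexa-1,5-dien-1-yl]oxy}silane
Product: 8 rac-(4S,6R)-4-allyl-6-[(tert-butyldimethylsilyl)oxy]-3,5,5-trimethylcyclohex-2-en-1-one
Conditions: mCPBA, NaHCO3, CH2Cl2, −20 → 0 °C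
Reagents that add atoms: 3-chloroperoxybenzoic acid, OOC(=O)c1cccc(Cl)c1
Why: Rubottom oxidation: the peracid epoxidises the electron-rich silyloxy alkene in preference to the allyl group and the silyl group migrates to the new oxygen, giving the α'-silyloxy enone. Attack on C3 from the face opposite the C5 allyl group should give the 3,5-trans isomer; this stereocentre is temporary.

Step 6
Reactants: 8 rac-(4S,6R)-4-allyl-6-[(tert-butyldimethylsilyl)oxy]-3,5,5-trimethylcyclohex-2-en-1-one
Product: 9 rac-(1S,4S,6R)-4-allyl-6-[(tert-butyldimethylsilyl)oxy]-3,5,5-trimethylcyclohex-2-en-1-ol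
Conditions: LiBH(s-Bu)3, THF, −78 °C; then aq. NaOH, H2O2, 0 °C
Reagents that add atoms: none
Why: 1,2-Reduction of a β,β-disubstituted enone by a bulky trialkylborohydride: hydride should approach C2 anti to the adjacent silyloxy group and away from the axial C4 methyl, which places the new hydroxyl cis to the silyloxy group and trans to the C5 allyl group.

Step 7
Reactants: 9 rac-(1S,4S,6R)-4-allyl-6-[(tert-butyldimethylsilyl)oxy]-3,5,5-trimethylcyclohex-2-en-1-ol
Product: 10 (1S,4S,6R)-4-allyl-6-[(tert-butyldimethylsilyl)oxy]-3,5,5-trimethylcyclohex-2-en-1-ol (single enantiomer)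
Conditions: vinyl acetate, Burkholderia cepacia lipase (immobilised), t-BuOMe, 35 °C, to slightly beyond half conversion; chromatography
Reagents that add atoms: none
Why: Lipase-catalysed kinetic resolution by irreversible transesterification: by the empirical size rule (silyloxy side large, vinylic side medium) the (1R)-alcohol should be acetylated and the needed (1S)-alcohol left; if the preference is the reverse, the acetate is taken on after methanolysis.

Step 8
Reactants: 10 (1S,4S,6R)-4-allyl-6-[(tert-butyldimethylsilyl)oxy]-3,5,5-trimethylcyclohex-2-en-1-ol; 11 3-[(4-methoxybenzyl)oxy]propanoic acid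
Product: 12 (1S,4S,6R)-4-allyl-6-[(tert-butyldimethylsilyl)oxy]-3,5,5-trimethylcyclohex-2-en-1-yl 3-[(4-methoxybenzyl)oxy]propanoate
Conditions: EDC·HCl, DMAP, CH2Cl2, 0 °C → rt
Reagents that add atoms: none
Why: Steglich esterification (carbodiimide activation, DMAP acyl transfer) of a hindered secondary alcohol; the allylic C–O bond is not ionised, so the carbinol configuration is retained.

Step 9
Reactants: 12 (1S,4S,6R)-4-allyl-6-[(tert-butyldimethylsilyl)oxy]-3,5,5-trimethylcyclohex-2-en-1-yl 3-[(4-methoxybenzyl)oxy]propanoate
Product: 15 (2S)-2-[(1R,4S,6S)-6-allyl-4-[(tert-butyldimethylsilyl)oxy]-1,5,5-trimethylcyclohex-2-en-1-yl]-3-[(4-methoxybenzyl)oxy]propanoic acid, via silyl ketene acetal 13 (not isolated), via trimethylsilyl ester 14 (not isolated)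
Conditions: LiN(i-Pr)2, THF–DMPU (4:1), −78 °C, 5 min; TMSCl, −78 °C; then → 50 °C; 1 M HCl work-up
Reagents that add atoms: chlorotrimethylsilane, C[Si](C)(C)Cl (its silicon is carried only by 13 and 14 and is lost on hydrolysis to 15)
Why: Ireland–Claisen rearrangement: enolisation with the polar cosolvent gives the (Z)-silyl ketene acetal 13 (CH2OPMB cis to OSiMe3), which rearranges suprafacially through a boat-like transition state, the chair being disfavoured because it forces the silyloxy-bearing carbon over ring A against the axial C4 methyl. The C9–C10 bond forms on the face that carried the C2 oxygen, anti to the C5 allyl group (sets C10), and the outward CH2OPMB group ends anti to the angular methyl once ring B is closed through the carboxyl carbon (sets C9); acid work-up hydrolyses silyl ester 14.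

Step 10
Reactants: 15 (2S)-2-[(1R,4S,6S)-6-allyl-4-[(tert-butyldimethylsilyl)oxy]-1,5,5-trimethylcyclohex-2-en-1-yl]-3-[(4-methoxybenzyl)oxy]propanoic acid
Product: 17 (3S)-3-[(1R,4S,6S)-6-allyl-4-[(tert-butyldimethylsilyl)oxy]-1,5,5-trimethylcyclohex-2-en-1-yl]-4-[(4-methoxybenzyl)oxy]butan-2-one, via dilithium gem-diolate 16 (not isolated)
Conditions: MeLi (3 equiv), Et2O, 0 °C → rt; inverse quench into cold 1 M HCl
Reagents that add atoms: methyllithium, [Li]C
Why: Methyl ketone synthesis by addition of methyllithium to a lithium carboxylate: the gem-diolate 16 resists a second addition and collapses to the ketone only on acidic quench; the carboxylate is not enolised, so C9 should be untouched.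

Step 11
Reactants: 17 (3S)-3-[(1R,4S,6S)-6-allyl-4-[(tert-butyldimethylsilyl)oxy]-1,5,5-trimethylcyclohex-2-en-1-yl]-4-[(4-methoxybenzyl)oxy]butan-2-one
Product: 18 1-({[(2S)-2-[(1R,4S,6S)-6-allyl-4-[(tert-butyldimethylsilyl)oxy]-1,5,5-trimethylcyclohex-2-en-1-yl]-3-methylbut-3-en-1-yl]oxy}methyl)-4-methoxybenzene (ring A triene: C5 allyl, C9 isopropenyl and CH2OPMB, C3 OTBS, C1=C2)
Conditions: Cp2TiMe2 (3 equiv), toluene–THF, 65 °C, dark
Reagents that add atoms: dimethyltitanocene (bis(cyclopentadienyl)dimethyltitanium, Cp2TiMe2), C[Ti](C)(C1C=CC=C1)C1C=CC=C1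
Why: Petasis methylenation: on heating, Cp2TiMe2 loses methane to give the titanium methylidene Cp2Ti=CH2, which adds to the ketone to form an oxatitanacyclobutane and cycloreverts to the 1,1-disubstituted alkene and titanocene oxide. The reagent is neither basic nor Lewis acidic, so the C9 stereocentre, the β-alkoxy group and the allylic silyl ether should not be exposed to enolisation or ionisation; the acetyl group becomes the isopropenyl arm.

Step 12
Reactants: 18 ring A triene (C5 allyl, C9 isopropenyl and CH2OPMB, C3 OTBS, C1=C2)
Product: 19 (3S,5S,9S,10R)-3-[(tert-butyldimethylsilyl)oxy]-11-[(4-methoxybenzyl)oxy]drima-1,7-diene (drimane numbering; trans-fused, C11 anti to the C10 methyl)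
Conditions: second-generation Grubbs catalyst (H2IMes)(PCy3)Cl2Ru=CHPh (5 mol %), CH2Cl2 (0.005 M), 40 °C, argon sparge
Reagents that add atoms: none
Why: Ring-closing olefin metathesis by the Chauvin mechanism: the ruthenium benzylidene exchanges onto the unhindered terminal allyl alkene, the new alkylidene at C7 adds across the isopropenyl alkene to a ruthenacyclobutane, and cycloreversion releases the C7=C8 alkene, with ethene leaving from the Ru=CH2 carrier. The closest known reaction type is ring closure of a monosubstituted alkene with a 1,1-disubstituted alkene to a 1-methylcyclohexene, routine with second-generation catalysts. Ring B closes as a six-membered carbocycle by joining the terminal sp2 carbons of arms held on C5 and on C9 (attached to C10); both arms are equatorial in the reacting conformer of ring A, so the ring formed is trans-fused. No stereocentre is created, and C5, C9 and C10 are remote from the reacting carbons under neutral conditions. Chemoselectivity among three alkenes is required: the C1=C2 alkene is internal, unstrained and flanked by the quaternary C10 and the silyloxy-bearing C3, so it should neither load the catalyst nor accept the alkylidene, and opening ring A has no driving force. High dilution and removal of ethene favour cyclisation over dimerisation through the allyl group. Because the double bond can only form between the two carbons the arms supply, exocyclic and tetrasubstituted isomers are excluded by construction.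

Step 13
Reactants: 19 (3S,5S,9S,10R)-3-[(tert-butyldimethylsilyl)oxy]-11-[(4-methoxybenzyl)oxy]drima-1,7-diene
Product: 20 (3S,5S,9S,10R)-3-[(tert-butyldimethylsilyl)oxy]-11-[(4-methoxybenzyl)oxy]drim-7-ene
Conditions: H2 (4 atm), RhCl(PPh3)3 (10 mol %), benzene–EtOH, rt
Reagents that add atoms: none
Why: Homogeneous hydrogenation with Wilkinson's catalyst RhCl(PPh3)3, which discriminates by substitution: the cis-disubstituted C1=C2 alkene should be reduced while the trisubstituted C7=C8 alkene is left in place without the allylic isomerisation common on Pd/C; the ethers are inert.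

Step 14
Reactants: 20 (3S,5S,9S,10R)-3-[(tert-butyldimethylsilyl)oxy]-11-[(4-methoxybenzyl)oxy]drim-7-ene
Product: 21 (3S,5S,9S,10R)-3-[(tert-butyldimethylsilyl)oxy]drim-7-en-11-ol
Conditions: DDQ, CH2Cl2–pH 7 buffer, 0 °C → rt
Reagents that add atoms: none
Why: Oxidative cleavage of a p-methoxybenzyl ether by DDQ (benzylic hydride abstraction, hydrolysis of the oxocarbenium ion); the silyl ether and the trisubstituted alkene should be untouched under buffered conditions.

Step 15
Reactants: 21 (3S,5S,9S,10R)-3-[(tert-butyldimethylsilyl)oxy]drim-7-en-11-ol; 22 umbelliferone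
Product: 23 7-{[(3S,5S,9S,10R)-3-[(tert-butyldimethylsilyl)oxy]drim-7-en-11-yl]oxy}-2H-chromen-2-one
Conditions: PPh3, DIAD, THF, 0 → 40 °C
Reagents that add atoms: none
Why: Mitsunobu etherification: the primary C11 alcohol is activated as its oxyphosphonium salt and displaced by the phenoxide of umbelliferone (pKa about 8); no stereocentre is involved, and the neutral conditions avoid elimination towards C9 and opening of the lactone.

Step 16
Reactants: 23 7-{[(3S,5S,9S,10R)-3-[(tert-butyldimethylsilyl)oxy]drim-7-en-11-yl]oxy}-2H-chromen-2-one
Product: 24 7-{[(3S,5S,9S,10R)-3-hydroxydrim-7-en-11-yl]oxy}-2H-chromen-2-one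
Conditions: HF·pyridine, THF–pyridine, 0 °C → rt
Reagents that add atoms: none
Why: Fluoride-mediated cleavage of the silyl ether under mildly acidic conditions, chosen over basic fluoride sources so that the coumarin lactone stays closed.

Step 17
Reactants: 24 7-{[(3S,5S,9S,10R)-3-hydroxydrim-7-en-11-yl]oxy}-2H-chromen-2-one
Product: 25 7-{[(1S,4aS,8aR)-2,5,5,8a-tetramethyl-6-oxo-1,4,4a,5,6,7,8,8a-octahydronaphthalen-1-yl]methoxy}-2H-chromen-2-one (target; 5S,9S,10R in drimane numbering)
Conditions: Dess–Martin periodinane, NaHCO3, CH2Cl2, rt
Reagents that add atoms: none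
Why: Dess–Martin oxidation of the secondary C3 alcohol to the ketone under buffered neutral conditions; it erases the temporary C3 stereocentre and should leave the alkene, the aryl ether and the coumarin untouched.

## Compound list

1 | dimedone (5,5-dimethylcyclohexane-1,3-dione) | CC1(C)CC(=O)CC(=O)C1 | starting material
2 | 3-ethoxy-5,5-dimethylcyclohex-2-en-1-one | CCOC1=CC(=O)CC(C)(C)C1 | intermediate
3 | allyl bromide (3-bromoprop-1-ene) | C=CCBr | starting material
4 | rac-6-allyl-3-ethoxy-5,5-dimethylcyclohex-2-en-1-one | CCOC1=CC(=O)C(CC=C)C(C)(C)C1 | intermediate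
5 | 6-allyl-3-ethoxy-1,5,5-trimethylcyclohex-2-en-1-ol (1,2-adduct, diastereomer mixture, not isolated) | CCOC1=CC(C)(O)C(CC=C)C(C)(C)C1 | intermediate
6 | rac-4-allyl-3,5,5-trimethylcyclohex-2-en-1-one | CC1=CC(=O)CC(C)(C)C1CC=C | intermediate
7 | rac-tert-butyldimethyl{[3,3,5-trimethyl-4-(prop-2-en-1-yl)cyclohexa-1,5-dien-1-yl]oxy}silane | CC1=CC(O[Si](C)(C)C(C)(C)C)=CC(C)(C)C1CC=C | intermediate
8 | rac-(4S,6R)-4-allyl-6-[(tert-butyldimethylsilyl)oxy]-3,5,5-trimethylcyclohex-2-en-1-one (OTBS trans to allyl; racemic, one enantiomer drawn) | CC1=CC(=O)[C@H](O[Si](C)(C)C(C)(C)C)C(C)(C)[C@H]1CC=C | intermediate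
9 | rac-(1S,4S,6R)-4-allyl-6-[(tert-butyldimethylsilyl)oxy]-3,5,5-trimethylcyclohex-2-en-1-ol (OH cis to OTBS, trans to allyl; racemic, one enantiomer drawn) | CC1=C[C@H](O)[C@H](O[Si](C)(C)C(C)(C)C)C(C)(C)[C@H]1CC=C | intermediate
10 | (1S,4S,6R)-4-allyl-6-[(tert-butyldimethylsilyl)oxy]-3,5,5-trimethylcyclohex-2-en-1-ol (single enantiomer) | CC1=C[C@H](O)[C@H](O[Si](C)(C)C(C)(C)C)C(C)(C)[C@H]1CC=C | intermediate
11 | 3-[(4-methoxybenzyl)oxy]propanoic acid | OC(=O)CCOCc1ccc(OC)cc1 | starting material
12 | (1S,4S,6R)-4-allyl-6-[(tert-butyldimethylsilyl)oxy]-3,5,5-trimethylcyclohex-2-en-1-yl 3-[(4-methoxybenzyl)oxy]propanoate | CC1=C[C@H](OC(=O)CCOCc2ccc(OC)cc2)[C@H](O[Si](C)(C)C(C)(C)C)C(C)(C)[C@H]1CC=C | intermediate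
13 | (Z)-O-trimethylsilyl ketene acetal of 12 (CH2OPMB cis to OSiMe3; not isolated) | CC1=C[C@H](O/C(O[Si](C)(C)C)=C/COCc2ccc(OC)cc2)[C@H](O[Si](C)(C)C(C)(C)C)C(C)(C)[C@H]1CC=C | intermediate
14 | trimethylsilyl ester of acid 15 (not isolated) | C=CC[C@@H]1C(C)(C)[C@@H](O[Si](C)(C)C(C)(C)C)C=C[C@@]1(C)[C@@H](COCc2ccc(OC)cc2)C(=O)O[Si](C)(C)C | intermediate
15 | (2S)-2-[(1R,4S,6S)-6-allyl-4-[(tert-butyldimethylsilyl)oxy]-1,5,5-trimethylcyclohex-2-en-1-yl]-3-[(4-methoxybenzyl)oxy]propanoic acid | C=CC[C@@H]1C(C)(C)[C@@H](O[Si](C)(C)C(C)(C)C)C=C[C@@]1(C)[C@@H](COCc2ccc(OC)cc2)C(=O)O | intermediate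
16 | dilithium gem-diolate from 15 and methyllithium (not isolated) | C=CC[C@@H]1C(C)(C)[C@@H](O[Si](C)(C)C(C)(C)C)C=C[C@@]1(C)[C@@H](COCc2ccc(OC)cc2)C(C)([O-])[O-].[Li+].[Li+] | intermediate
17 | (3S)-3-[(1R,4S,6S)-6-allyl-4-[(tert-butyldimethylsilyl)oxy]-1,5,5-trimethylcyclohex-2-en-1-yl]-4-[(4-methoxybenzyl)oxy]butan-2-one | C=CC[C@@H]1C(C)(C)[C@@H](O[Si](C)(C)C(C)(C)C)C=C[C@@]1(C)[C@@H](COCc2ccc(OC)cc2)C(C)=O | intermediate
18 | 1-({[(2S)-2-[(1R,4S,6S)-6-allyl-4-[(tert-butyldimethylsilyl)oxy]-1,5,5-trimethylcyclohex-2-en-1-yl]-3-methylbut-3-en-1-yl]oxy}methyl)-4-methoxybenzene (metathesis precursor) | C=CC[C@@H]1C(C)(C)[C@@H](O[Si](C)(C)C(C)(C)C)C=C[C@@]1(C)[C@@H](COCc2ccc(OC)cc2)C(C)=C | intermediate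
19 | (3S,5S,9S,10R)-3-[(tert-butyldimethylsilyl)oxy]-11-[(4-methoxybenzyl)oxy]drima-1,7-diene (drimane numbering; metathesis product) | CC1=CC[C@@H]2C(C)(C)[C@@H](O[Si](C)(C)C(C)(C)C)C=C[C@@]2(C)[C@H]1COCc1ccc(OC)cc1 | intermediate
20 | (3S,5S,9S,10R)-3-[(tert-butyldimethylsilyl)oxy]-11-[(4-methoxybenzyl)oxy]drim-7-ene | CC1=CC[C@@H]2C(C)(C)[C@@H](O[Si](C)(C)C(C)(C)C)CC[C@@]2(C)[C@H]1COCc1ccc(OC)cc1 | intermediate
21 | (3S,5S,9S,10R)-3-[(tert-butyldimethylsilyl)oxy]drim-7-en-11-ol | CC1=CC[C@@H]2C(C)(C)[C@@H](O[Si](C)(C)C(C)(C)C)CC[C@@]2(C)[C@H]1CO | intermediate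
22 | umbelliferone (7-hydroxy-2H-chromen-2-one) | O=c1ccc2ccc(O)cc2o1 | starting material
23 | 7-{[(3S,5S,9S,10R)-3-[(tert-butyldimethylsilyl)oxy]drim-7-en-11-yl]oxy}-2H-chromen-2-one | CC1=CC[C@@H]2C(C)(C)[C@@H](O[Si](C)(C)C(C)(C)C)CC[C@@]2(C)[C@H]1COc1ccc2ccc(=O)oc2c1 | intermediate
24 | 7-{[(3S,5S,9S,10R)-3-hydroxydrim-7-en-11-yl]oxy}-2H-chromen-2-one | CC1=CC[C@@H]2C(C)(C)[C@@H](O)CC[C@@]2(C)[C@H]1COc1ccc2ccc(=O)oc2c1 | intermediate
25 | 7-{[(1S,4aS,8aR)-2,5,5,8a-tetramethyl-6-oxo-1,4,4a,5,6,7,8,8a-octahydronaphthalen-1-yl]methoxy}-2H-chromen-2-one | CC1=CC[C@@H]2C(C)(C)C(=O)CC[C@@]2(C)[C@H]1COc1ccc2ccc(=O)oc2c1 | target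

## Step count and risks

Total step count: 17. Longest linear sequence: 17 steps (1 → 25); compounds 3, 11 and 22 are bought.

**Step 12 (key step).** Ring closure may be slow and lose out to dimerisation through the allyl group. The reacting conformer needs both arms equatorial, which forces the C4 and C10 methyl groups syn-axial, and the accepting alkene is 1,1-disubstituted next to a branched carbon. Fallback: the same C7=C8 bond is made by carbonyl coupling, setting out from 17. Selective cleavage of the terminal allyl alkene (OsO4 cat., NaIO4, 2,6-lutidine, dioxane–water; the internal C1=C2 alkene is shielded by C10 and C3) gives keto aldehyde F1. Intramolecular McMurry coupling with low-valent titanium (TiCl3(DME)1.5, Zn–Cu, DME, reflux) joins C7 and C8 and returns to the route at 19.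

**Step 9.** The ester enolate may lose p-methoxybenzyl oxide by E1cB elimination before it is silylated, or the ketene acetal geometry may erode and lower the C9 selectivity. Both follow from the β-alkoxy group and the minutes the free enolate spends in a polar medium. Fallback: a dianionic Ireland–Claisen rearrangement, setting out from 12. DDQ removes the PMB group to give β-hydroxy ester F2. Two equivalents of LiN(i-Pr)2 then form the chelated alkoxide–enolate, which cannot eliminate and has the same enolate geometry; silylation with TMSCl and warming give, after acid work-up, hydroxy acid F3. MeLi converts F3 to hydroxy ketone F4, and 4-methoxybenzyl trichloroacetimidate with catalytic acid returns to the route at 17.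

**Step 7.** The enzyme may acylate neither enantiomer, or both without discrimination, because the carbinol is flanked by a silyloxy group and a syn-axial methyl. Fallback: covalent resolution, setting out from 9. Esterification with (S)-2-methoxy-2-phenylacetic acid (DCC, DMAP cat.) gives the diastereomeric esters F5 (from the 1S alcohol) and F6 (from the 1R alcohol), which are separated by chromatography. Hydrolysis of F5 (LiOH, THF–water) returns to the route at 10.

**Step 13.** Hydrogenation of the hindered C1=C2 alkene may stall, or prolonged forcing may begin to isomerise or reduce C7=C8. Fallback: the alkene is removed by conjugate reduction, setting out from 19. Bu4NF gives allylic alcohol F7 and MnO2 gives enone F8. Conjugate reduction with [(Ph3P)CuH]6 gives saturated ketone F9, and DDQ gives keto alcohol F10. A Mitsunobu reaction of F10 with 22 (PPh3, DIAD) comes back to the route at 25.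

**Step 15.** Displacement at the oxyphosphonium stage may be sluggish because C11 is β-branched next to the quaternary C10, allowing alkylation of the reduced azodicarboxylate or elimination to compete. Fallback: the alcohol is used as the nucleophile in an aryl C–O coupling, setting out from 21. Coupling with purchased 7-bromo-2H-chromen-2-one ([(allyl)PdCl]2, RockPhos, Cs2CO3, toluene, 90 °C) returns to the route at 23 and makes no new intermediate (F0).

Further compounds

F1 | step 12 | keto aldehyde (17 with the C5 allyl group cleaved to CH2CHO; C9 acetyl and CH2OPMB, C3 OTBS, C1=C2; configuration as in 17) | O=CC[C@@H]1C(C)(C)[C@@H](O[Si](C)(C)C(C)(C)C)C=C[C@@]1(C)[C@@H](COCc2ccc(OC)cc2)C(C)=O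
F2 | step 9 | (1S,4S,6R)-4-allyl-6-[(tert-butyldimethylsilyl)oxy]-3,5,5-trimethylcyclohex-2-en-1-yl 3-hydroxypropanoate | CC1=C[C@H](OC(=O)CCO)[C@H](O[Si](C)(C)C(C)(C)C)C(C)(C)[C@H]1CC=C
F3 | step 9 | (2S)-2-[(1R,4S,6S)-6-allyl-4-[(tert-butyldimethylsilyl)oxy]-1,5,5-trimethylcyclohex-2-en-1-yl]-3-hydroxypropanoic acid | C=CC[C@@H]1C(C)(C)[C@@H](O[Si](C)(C)C(C)(C)C)C=C[C@@]1(C)[C@@H](CO)C(=O)O
F4 | step 9 | (3S)-3-[(1R,4S,6S)-6-allyl-4-[(tert-butyldimethylsilyl)oxy]-1,5,5-trimethylcyclohex-2-en-1-yl]-4-hydroxybutan-2-one | C=CC[C@@H]1C(C)(C)[C@@H](O[Si](C)(C)C(C)(C)C)C=C[C@@]1(C)[C@@H](CO)C(C)=O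
F5 | step 7 | (1S,4S,6R)-4-allyl-6-[(tert-butyldimethylsilyl)oxy]-3,5,5-trimethylcyclohex-2-en-1-yl (2S)-2-methoxy-2-phenylacetate | CC1=C[C@H](OC(=O)[C@@H](OC)c2ccccc2)[C@H](O[Si](C)(C)C(C)(C)C)C(C)(C)[C@H]1CC=C
F6 | step 7 | (1R,4R,6S)-4-allyl-6-[(tert-butyldimethylsilyl)oxy]-3,5,5-trimethylcyclohex-2-en-1-yl (2S)-2-methoxy-2-phenylacetate | CC1=C[C@@H](OC(=O)[C@@H](OC)c2ccccc2)[C@@H](O[Si](C)(C)C(C)(C)C)C(C)(C)[C@@H]1CC=C
F7 | step 13 | (3S,5S,9S,10R)-11-[(4-methoxybenzyl)oxy]drima-1,7-dien-3-ol | CC1=CC[C@@H]2C(C)(C)[C@@H](O)C=C[C@@]2(C)[C@H]1COCc1ccc(OC)cc1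
F8 | step 13 | (5S,9S,10R)-11-[(4-methoxybenzyl)oxy]drima-1,7-dien-3-one | CC1=CC[C@@H]2C(C)(C)C(=O)C=C[C@@]2(C)[C@H]1COCc1ccc(OC)cc1
F9 | step 13 | (5S,9S,10R)-11-[(4-methoxybenzyl)oxy]drim-7-en-3-one | CC1=CC[C@@H]2C(C)(C)C(=O)CC[C@@]2(C)[C@H]1COCc1ccc(OC)cc1
F10 | step 13 | (5S,9S,10R)-11-hydroxydrim-7-en-3-one | CC1=CC[C@@H]2C(C)(C)C(=O)CC[C@@]2(C)[C@H]1CO
F0 | step 15 | none | none
A1 | alternative 1 | 9,10-methano alcohol (cyclopropane on the hydroxyl face, C3 ethylene ketal) | O[C@@H]1CC[C@@H]2C(C)(C)C3(OCCO3)CC[C@]24C[C@H]14
A2 | alternative 1 | allylic alcohol with C9=C10 alkene, C8 hydroxyl and C3 ethylene ketal | O[C@@H]1CC[C@@H]2C(C)(C)C3(OCCO3)CCC2=C1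
A3 | alternative 2 | endo Diels–Alder adduct (C5=C6 enol ether, C9 acyl anti to C10 methyl) | C[C@@H]1CC(OCC)=C2C(C)(C)C3(OCCO3)CC[C@@]2(C)[C@H]1C(=O)N1CCOC1=O
A4 | alternative 2 | 3-[(E)-but-2-enoyl]-1,3-oxazolidin-2-one | C/C=C/C(=O)N1CCOC1=O
A5 | alternative 2 | 7-(1-ethoxyethenyl)-6,6,8-trimethyl-1,4-dioxaspiro[4.5]dec-7-ene | C=C(OCC)C1=C(C)CCC2(OCCO2)C1(C)C
A6 | alternative 3 | cis-fused quinone Diels–Alder adduct (C3 silyl enol ether, C6 and C9 ketones, C7=C8) | CC1=CC(=O)[C@H]2C(C)(C)C(O[Si](C(C)C)(C(C)C)C(C)C)=CC[C@@]2(C)C1=O
A7 | alternative 3 | 2,6-dimethyl-1,4-benzoquinone | CC1=CC(=O)C=C(C)C1=O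
A8 | alternative 3 | triisopropyl[(4-methylpenta-1,3-dien-3-yl)oxy]silane | C=CC(O[Si](C(C)C)(C(C)C)C(C)C)=C(C)C
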